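**Plan**

- Retrosynthesis: the 5-OH is traced back to a 5-OMe and the C2=C3 double bond to a flavanone. Ring C is then cut at O1–C8a, C4–C4a and O1–C2, leaving a benzyne (C4a≡C8a) and (Z)-α-methoxy-4-methoxycinnamic acid.
- Enabling feature: ring A carries an oxygen on each of C5, C6, C7 and C8, so the aryne spanning C4a/C8a is 3,4,5,6-tetramethoxybenzyne. Its two termini are equivalent, so either may become C4a and no regiochemical question arises.
- Forward: ring A comes from 1,2,3,4-tetramethoxybenzene (hydroxylation, bromination, retro-Brook/triflation). Ring B with C2 and C3 comes from anisaldehyde and methyl methoxyacetate. The two pieces are joined and the pyranone ring is closed in one operation, then dehydrogenation and chelation-controlled 5-O-demethylation finish the route.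
- Stereochemistry: the target has no stereocentre. C2 and C3 of the flavanone arise without control and both become sp2 in the next step.

Key step: step 5

Assumption: 5-hydroxyauranetin has no stereocentre, stereogenic double bond or axis, so the constitution drawn is its only stereoisomer and nothing has to be induced or resolved.

**Route**

Step 1
Reactants: 1 1,2,3,4-tetramethoxybenzene
Product: 4 2,3,4,5-tetramethoxyphenol, via aryllithium 2 (not isolated), via dimethyl arylboronate 3 (not isolated)
Conditions: n-BuLi, TMEDA, THF, −20 to 0 °C; B(OMe)3, −78 °C to rt; AcOH, 30% aq. H2O2, 0 °C to rt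
Reagents that add atoms: hydrogen peroxide, OO
Why: Directed ortho-metalation at one of the two equivalent ring C–H positions (each ortho to OMe), borylation of the aryllithium and boronate oxidation (1,2-aryl shift from boron to oxygen) should give the phenol in one flask.

Step 2
Reactants: 4 2,3,4,5-tetramethoxyphenol
Product: 5 2-bromo-3,4,5,6-tetramethoxyphenol
Conditions: NBS, CH2Cl2, −20 to 0 °C
Reagents that add atoms: N-bromosuccinimide, O=C1CCC(=O)N1Br
Why: Electrophilic aromatic bromination can only occur at the single unsubstituted ring carbon, which is ortho to the activating OH; low temperature and exact stoichiometry are chosen to suppress oxidation of the electron-rich phenol.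

Step 3
Reactants: 5 2-bromo-3,4,5,6-tetramethoxyphenol
Product: 8 2,3,4,5-tetramethoxy-6-(trimethylsilyl)phenyl trifluoromethanesulfonate, via aryl trimethylsilyl ether 6 (not isolated), via lithium 2-silylphenoxide 7 (not isolated)
Conditions: HMDS, THF, 70 °C, then evaporation; n-BuLi, THF, −100 to −78 °C; Tf2O, −100 to −78 °C
Reagents that add atoms: hexamethyldisilazane, C[Si](C)(C)N[Si](C)(C)C; trifluoromethanesulfonic anhydride, O=S(=O)(OS(=O)(=O)C(F)(F)F)C(F)(F)F
Why: O-Silylation, bromine–lithium exchange, retro-Brook 1,3-O→C silyl shift and triflation of the resulting phenoxide form the standard one-flask route to 2-silylaryl triflates, which is known to tolerate methoxy groups flanking both the silyl and the triflate position.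

Step 4
Reactants: 9 4-methoxybenzaldehyde; 10 methyl methoxyacetate
Product: 12 (Z)-2-methoxy-3-(4-methoxyphenyl)acrylic acid, via methyl ester 11 (not isolated)
Conditions: NaOMe, MeOH, 0 °C to reflux; aq. NaOH, reflux; HCl, 0 °C to pH 2
Reagents that add atoms: sodium hydroxide, [Na+].[OH-]
Why: Claisen-type aldol condensation of the ester enolate with the non-enolisable aldehyde and E1cB dehydration should give the thermodynamically preferred Z enol-ether ester (aryl trans to the carbonyl), which is saponified in the same flask; the alkene geometry is lost in step 5 and is of no consequence.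

Step 5
Reactants: 8 2,3,4,5-tetramethoxy-6-(trimethylsilyl)phenyl trifluoromethanesulfonate; 12 (Z)-2-methoxy-3-(4-methoxyphenyl)acrylic acid
Product: 16 3,5,6,7,8-pentamethoxy-2-(4-methoxyphenyl)chroman-4-one (racemic cis/trans mixture), via tetramethoxybenzyne 13 (not isolated), via 2-acyloxyaryl cesium 14 (not isolated), via chalcone phenoxide 15 (not isolated)
Conditions: CsF (4 equiv), THF, 125 °C, sealed tube; 8 in slight excess (1.3 equiv)
Reagents that add atoms: none
Why: Fluoride-induced 1,2-elimination of 8 gives aryne 13, the cesium carboxylate of 12 adds to it (O1–C8a), and the resulting ortho aryl anion 14 attacks its own ester carbonyl through a four-membered alkoxide that reopens to the ortho-acyl phenoxide 15 (C4–C4a), a net insertion of the aryne into the acyl C–O σ bond by an anionic Fries-type shift. The closest known reaction type is the CsF-mediated aryne insertion into carboxylic acid C–O bonds at elevated temperature and its cascade with α,β-unsaturated acids to 4-chromanones; the α-methoxy group and the tetramethoxy aryne are new substrates within that class. Ring C then closes by 6-endo-trig oxa-Michael addition of the phenoxide oxygen to the β-carbon (O1–C2), and the methoxy group ortho to the acyl group (the later 5-OMe) twists the aroyl unit and should bias the chalcone–flavanone equilibrium towards the closed form. C2 and C3 arise without control (C3 by protonation of the enolate and epimerisable, so the 2,3-trans isomer is expected to predominate) and the mixture is carried on because both centres are removed in step 6. The selectivity needed is acyl transfer over protonation of 14, which would stop at the aryl ester; the aprotic medium, the proximity of the ester carbonyl and the high temperature are chosen to secure it. Regioselectivity of the carboxylate addition does not arise because 13 is symmetrical, and any chalcone that stays open converges on 18 under the conditions of step 6.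

Step 6
Reactants: 16 3,5,6,7,8-pentamethoxy-2-(4-methoxyphenyl)chroman-4-one
Product: 18 3,5,6,7,8-pentamethoxy-2-(4-methoxyphenyl)-4H-chromen-4-one, via 3-iodoflavanone 17 (not isolated)
Conditions: I2 (20 mol%), DMSO, 120 °C
Reagents that add atoms: none
Why: Iodine/DMSO dehydrogenation of a flavanone: enolisation towards C3 (the only α-C–H), α-iodination to 17 and loss of HI should give the conjugated chromone while DMSO reoxidises HI to iodine; ring A has no free position for iodination.

Step 7
Reactants: 18 3,5,6,7,8-pentamethoxy-2-(4-methoxyphenyl)-4H-chromen-4-one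
Product: 20 5-hydroxyauranetin [5-hydroxy-3,6,7,8-tetramethoxy-2-(4-methoxyphenyl)-4H-chromen-4-one], via dichloroboron chelate 19 (not isolated)
Conditions: BCl3 (1.2 equiv), CH2Cl2, −78 to 0 °C; then H2O/MeOH
Reagents that add atoms: none
Why: Chelation-controlled ether cleavage: boron binds the C4 carbonyl and the peri 5-methoxy oxygen in a six-membered chelate, so chloride should demethylate only that ether, and hydrolysis of 19 frees the hydrogen-bonded 5-OH; the 3-OMe could only form a less favoured five-membered chelate and should survive at low temperature with near-stoichiometric reagent.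

**Compound list**

1 | 1,2,3,4-tetramethoxybenzene | COc1ccc(OC)c(OC)c1OC | starting material
2 | (2,3,4,5-tetramethoxyphenyl)lithium (in-flask species) | [Li]c1cc(OC)c(OC)c(OC)c1OC | intermediate
3 | dimethyl (2,3,4,5-tetramethoxyphenyl)boronate (in-flask species) | COB(OC)c1cc(OC)c(OC)c(OC)c1OC | intermediate
4 | 2,3,4,5-tetramethoxyphenol | Oc1cc(OC)c(OC)c(OC)c1OC | intermediate
5 | 2-bromo-3,4,5,6-tetramethoxyphenol | Oc1c(Br)c(OC)c(OC)c(OC)c1OC | intermediate
6 | (2-bromo-3,4,5,6-tetramethoxyphenoxy)trimethylsilane (in-flask species) | C[Si](C)(C)Oc1c(Br)c(OC)c(OC)c(OC)c1OC | intermediate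
7 | lithium 2,3,4,5-tetramethoxy-6-(trimethylsilyl)phenoxide (in-flask species) | [Li+].[O-]c1c([Si](C)(C)C)c(OC)c(OC)c(OC)c1OC | intermediate
8 | 2,3,4,5-tetramethoxy-6-(trimethylsilyl)phenyl trifluoromethanesulfonate | COc1c(OC)c(OC)c(OS(=O)(=O)C(F)(F)F)c([Si](C)(C)C)c1OC | intermediate
9 | 4-methoxybenzaldehyde | COc1ccc(C=O)cc1 | starting material
10 | methyl methoxyacetate | COCC(=O)OC | starting material
11 | methyl (Z)-2-methoxy-3-(4-methoxyphenyl)acrylate (in-flask species) | COC(=O)/C(OC)=C/c1ccc(OC)cc1 | intermediate
12 | (Z)-2-methoxy-3-(4-methoxyphenyl)acrylic acid | OC(=O)/C(OC)=C/c1ccc(OC)cc1 | intermediate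
13 | 3,4,5,6-tetramethoxybenzyne (in-flask species) | COC1=C(OC)C(OC)=C(OC)C#C1 | intermediate
14 | 2-{[(Z)-2-methoxy-3-(4-methoxyphenyl)acryloyl]oxy}-3,4,5,6-tetramethoxyphenylcesium (in-flask species) | [Cs]c1c(OC)c(OC)c(OC)c(OC)c1OC(=O)/C(OC)=C/c1ccc(OC)cc1 | intermediate
15 | cesium 2-[(Z)-2-methoxy-3-(4-methoxyphenyl)acryloyl]-3,4,5,6-tetramethoxyphenoxide (in-flask species) | [Cs+].[O-]c1c(OC)c(OC)c(OC)c(OC)c1C(=O)/C(OC)=C/c1ccc(OC)cc1 | intermediate
16 | 3,5,6,7,8-pentamethoxy-2-(4-methoxyphenyl)chroman-4-one, racemic, mixture of 2,3-cis and 2,3-trans isomers | COc1ccc(C2Oc3c(OC)c(OC)c(OC)c(OC)c3C(=O)C2OC)cc1 | intermediate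
17 | 3-iodo-3,5,6,7,8-pentamethoxy-2-(4-methoxyphenyl)chroman-4-one, stereoisomer mixture (in-flask species) | COc1ccc(C2Oc3c(OC)c(OC)c(OC)c(OC)c3C(=O)C2(I)OC)cc1 | intermediate
18 | 3,5,6,7,8-pentamethoxy-2-(4-methoxyphenyl)-4H-chromen-4-one | COc1ccc(-c2oc3c(OC)c(OC)c(OC)c(OC)c3c(=O)c2OC)cc1 | intermediate
19 | 5-(dichloroboryloxy)-3,6,7,8-tetramethoxy-2-(4-methoxyphenyl)-4H-chromen-4-one, boron chelated by the C4 carbonyl (in-flask species) | COc1ccc(-c2oc3c(OC)c(OC)c(OC)c(OB(Cl)Cl)c3c(=O)c2OC)cc1 | intermediate
20 | 5-hydroxyauranetin, 5-hydroxy-3,6,7,8-tetramethoxy-2-(4-methoxyphenyl)-4H-chromen-4-one | COc1ccc(-c2oc3c(OC)c(OC)c(OC)c(O)c3c(=O)c2OC)cc1 | target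

**Step count**

Total: 7 steps. Longest linear sequence: 6 steps (1, 2, 3, 5, 6, 7); step 4 is a one-step branch.

**Steps most likely to fail**

Step 5. The aryl anion may be protonated before it transfers the acyl group, so that the reaction stops at O-arylation. Addition of the carboxylate to the electron-rich aryne, which has a methoxy group beside each terminus, may be slow. The intermediate phenoxide may also be arylated by a second aryne. The fallback generates the same ortho-acyloxy aryl anion without an aryne and without a proton source. It sets out from bromophenol 5 and acid 12, which are coupled (EDC·HCl, DMAP, CH2Cl2) to 2-bromo-3,4,5,6-tetramethoxyphenyl (Z)-2-methoxy-3-(4-methoxyphenyl)acrylate F1. Bromine–lithium exchange (n-BuLi, THF, −100 °C) should be followed by anionic Fries 1,3-O→C acyl migration, and after NH4Cl work-up this should give (Z)-1-(2-hydroxy-3,4,5,6-tetramethoxyphenyl)-2-methoxy-3-(4-methoxyphenyl)prop-2-en-1-one F2. Base-mediated oxa-Michael cyclisation (NaOAc, EtOH, reflux) then returns to the route at flavanone 16.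

Step 6. Iodination at the hindered, fully substituted C3 may be slow, the flavanone may reopen by retro-oxa-Michael reaction, and the anisyl ring may be iodinated at the high temperature. Partial loss of the 5-methyl group would be harmless, since step 7 removes it anyway. The fallback replaces the halogenation–elimination by a palladium-mediated dehydrogenation of a preformed enol derivative. It sets out from 16, which is converted by soft enolisation (TMSOTf, Et3N, CH2Cl2, 0 °C) to trimethyl{[3,5,6,7,8-pentamethoxy-2-(4-methoxyphenyl)-2H-chromen-4-yl]oxy}silane F3. Saegusa–Ito oxidation (Pd(OAc)2, MeCN, rt) via the C3 palladium enolate and β-hydride elimination of the C2–H returns to the route at flavone 18.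

Step 2. NBS may oxidise the para-methoxyphenol (oxidative demethylation towards a benzoquinone) in competition with ring bromination. The fallback reverses the order of halogenation and hydroxylation so that no free phenol meets the brominating agent. It sets out from 1, which is brominated (NBS, MeCN, rt) to 1-bromo-2,3,4,5-tetramethoxybenzene F4. Deprotonation of the remaining ring C–H, flanked by bromine and methoxy, with LiTMP in the presence of B(OiPr)3 (THF, −78 °C) traps the aryllithium before it can lose LiBr and gives diisopropyl (2-bromo-3,4,5,6-tetramethoxyphenyl)boronate F5. Oxidation (H2O2, AcOH, 0 °C) returns to the route at bromophenol 5, bypassing steps 1 and 2.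

**Further compounds**

F1 | step 5 | 2-bromo-3,4,5,6-tetramethoxyphenyl (Z)-2-methoxy-3-(4-methoxyphenyl)acrylate | O=C(Oc1c(Br)c(OC)c(OC)c(OC)c1OC)/C(OC)=C/c1ccc(OC)cc1
F2 | step 5 | (Z)-1-(2-hydroxy-3,4,5,6-tetramethoxyphenyl)-2-methoxy-3-(4-methoxyphenyl)prop-2-en-1-one | Oc1c(OC)c(OC)c(OC)c(OC)c1C(=O)/C(OC)=C/c1ccc(OC)cc1
F3 | step 6 | trimethyl{[3,5,6,7,8-pentamethoxy-2-(4-methoxyphenyl)-2H-chromen-4-yl]oxy}silane (racemic) | COc1ccc(C2Oc3c(OC)c(OC)c(OC)c(OC)c3C(O[Si](C)(C)C)=C2OC)cc1
F4 | step 2 | 1-bromo-2,3,4,5-tetramethoxybenzene | COc1cc(Br)c(OC)c(OC)c1OC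
F5 | step 2 | diisopropyl (2-bromo-3,4,5,6-tetramethoxyphenyl)boronate | CC(C)OB(OC(C)C)c1c(Br)c(OC)c(OC)c(OC)c1OC
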